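**Strategy**

The ester and the veratryl styrene are removed first, leaving an anti 1,3-diol: the benzylic oxygen on C1, the methine C2 and its CH2–O arm C3. This O–C1–C2–C3–O array, with C1 para-methoxybenzylic, is what formaldehyde leaves when it adds to an E aryl alkene. One catalytic asymmetric Prins reaction therefore adds two formaldehyde units across the anisyl alkene of the skipped diene (E)-1-(4-methoxyphenyl)penta-1,4-diene, forming C2–C3, C1–O and the acetal link, closing a trans-4,5-disubstituted 1,3-dioxane ring and setting both stereocentres. The spare vinyl group later receives the dimethoxyphenyl unit by cross-metathesis, and the Z-hydroxymethylbutenoyl group is attached last.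

Key step: step 2

Remark on the structures: the alcohol part of the target is (1S,2S) (benzylic C1, methine C2), which corresponds to the trans (4S,5S) dioxane. The acyl part is the Z acid (CH3 cis to the carboxyl), the less stable geometry, so it is made by a kinetic syn addition to an alkyne.

Assumption: the sense of induction of the confined acid on an internal styrene cannot be read from terminal styrenes, so the catalyst antipode is fixed after a first pair of test runs. Paraformaldehyde is drawn as its monomer; the dioxane takes up two CH2O units, one entered as reactant 4 and the second as an atom-adding reagent from the same paraformaldehyde.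

Remark on the order of steps: the acetal is opened while the side chain is still a plain vinyl group, so no electron-rich styrene is present that could capture the transient O–CH2 electrophile in an intramolecular Prins closure.

**Route**

Step 1
Reactants: 1 (E)-2-(4-methoxyphenyl)vinylboronic acid; 2 allyl bromide
Product: 3 (E)-1-methoxy-4-(penta-1,4-dienyl)benzene
Conditions: Pd(PPh3)4 (3 mol %), K2CO3 (2 equiv), THF/H2O 9:1, 50 °C
Reagents that add atoms: none
Why: Suzuki–Miyaura allylation, in which allyl bromide adds oxidatively to zerovalent palladium, the alkenylboronate transmetalates with retention of the E geometry and reductive elimination gives the 1,4-diene; the allyl unit is symmetrical, so no regiochemical question arises.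

Step 2
Reactants: 3 (E)-1-methoxy-4-(penta-1,4-dienyl)benzene; 4 paraformaldehyde (first CH2O unit)
Product: 5 (4S,5S)-4-(4-methoxyphenyl)-5-(prop-2-enyl)-1,3-dioxane (trans)
Conditions: (CH2O)n (4 equiv of CH2O), confined imino-imidodiphosphoric acid (ArBINOL)P(=NTf)–NH–P(=O)(ArBINOL) [iIDP; ArBINOL = 3,3'-bis(heptafluoro-2-naphthyl)-1,1'-binaphthalene-2,2'-diolate, single antipode] (5 mol %), cyclohexane, 20 °C
Reagents that add atoms: formaldehyde (second CH2O unit, from the same paraformaldehyde), C=O
Why: Proposed new method: the confined acid depolymerises paraformaldehyde and ion-pairs with a protonated formaldehyde–hemiformal unit built from two CH2O molecules, whose carbon is attacked by C2 of the anisyl alkene of 3 (C2–C3 bond) while the charge building at the para-methoxybenzylic C1 is quenched by the hemiformal oxygen (C1–O bond); the closest known reaction type is the confined-acid-catalysed asymmetric intermolecular Prins reaction of terminal styrenes with paraformaldehyde, together with the classical acid-mediated Prins reaction of anethole to its trans dioxane, and the new element is the use of the chiral catalyst on an internal E β-alkyl styrene. The 1,3-dioxane ring closes by O-to-C1 bond formation through a six-membered chair (the closing half of an asynchronous, formally [2+2+2] union of the alkene with two C=O units) in which aryl and allyl are both equatorial. C5 of 5 (C2 of the target) is set by the alkene face that the chiral counteranion leaves open to the electrophile, so the catalyst antipode decides 5S. C4 (C1 of the target) follows from C5, either by suprafacial C–C and C–O addition to the E alkene or, if the cation lives longer, by the diequatorial chair, and both paths give the trans ring and hence 4S. The step needs site selectivity over the terminal vinyl group, secured by the para-methoxy group, which makes only the C1=C2 alkene nucleophilic enough and stabilises charge at C1, whereas the unconjugated vinyl group can offer only a secondary cation.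

Step 3
Reactants: 5 (4S,5S)-4-(4-methoxyphenyl)-5-(prop-2-enyl)-1,3-dioxane
Product: 7 (1S,2S)-1-(4-methoxyphenyl)-2-(prop-2-enyl)propane-1,3-diol, via silyl ether bipyridinium triflate 6 (not isolated)
Conditions: TMSOTf (2 equiv), 2,2'-bipyridyl (3 equiv), CH2Cl2, 0 °C; then H2O, rt
Reagents that add atoms: trimethylsilyl triflate, C[Si](C)(C)OS(=O)(=O)C(F)(F)F, and 2,2'-bipyridyl, c1ccnc(c1)-c1ccccn1 (both carried only in 6; 7 keeps no atom of either)
Why: Silyl triflate–bipyridyl cleavage of a methylene acetal, in which silylation of the less hindered ring oxygen opens the O–CH2–O unit to an N-(alkoxymethyl)bipyridinium salt without free strong acid and water then hydrolyses this salt and the TMS ether, so the C1–O and C3–O bonds are never broken and both stereocentres are kept.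

Step 4
Reactants: 7 (1S,2S)-1-(4-methoxyphenyl)-2-(prop-2-enyl)propane-1,3-diol; 8 3,4-dimethoxystyrene
Product: 9 (1S,2S)-2-[(2E)-3-(3,4-dimethoxyphenyl)prop-2-enyl]-1-(4-methoxyphenyl)propane-1,3-diol
Conditions: 8 (3 equiv), second-generation Grubbs catalyst RuCl2(=CHPh)(H2IMes)(PCy3) (5 mol %), CH2Cl2, 40 °C
Reagents that add atoms: none
Why: Olefin cross-metathesis of a terminal alkene with a styrene, driven by loss of ethene and expected to give the aryl-conjugated alkene as the E isomer under thermodynamic control, with free hydroxyl groups tolerated by the ruthenium carbene.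

Step 5
Reactants: 10 ethyl but-2-ynoate; 4 paraformaldehyde (cracked to monomeric formaldehyde)
Product: 12 ethyl (2Z)-2-(hydroxymethyl)but-2-enoate, via alkenylalane 11 (not isolated)
Conditions: DIBAL-H (1.2 equiv), NMO (1.3 equiv), THF, 0 °C; then HCHO (gas from 4), 0 °C to rt; aqueous work-up
Reagents that add atoms: diisobutylaluminium hydride, CC(C)C[AlH]CC(C)C (its aluminium and isobutyl groups stay only in 11; 12 keeps its hydrogen alone)
Why: Reductive aldol by vinylalumination, in which conjugate syn hydroalumination puts hydride on C3 and aluminium on C2 and the alkenylalane then adds to formaldehyde with retention, so H and CH2OH end up cis and the methyl group cis to the ester, which is the Z isomer.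

Step 6
Reactants: 12 ethyl (2Z)-2-(hydroxymethyl)but-2-enoate
Product: 13 ethyl (2Z)-2-[(tert-butyldimethylsilyloxy)methyl]but-2-enoate
Conditions: TBSCl, imidazole, CH2Cl2, 0 °C to rt
Reagents that add atoms: tert-butyldimethylsilyl chloride, CC(C)(C)[Si](C)(C)Cl
Why: Standard silylation of a primary allylic alcohol through the N-silylimidazolium species, which leaves the alkene geometry untouched.

Step 7
Reactants: 13 ethyl (2Z)-2-[(tert-butyldimethylsilyloxy)methyl]but-2-enoate
Product: 14 (2Z)-2-[(tert-butyldimethylsilyloxy)methyl]but-2-enoic acid
Conditions: LiOH·H2O, THF/H2O, 0 °C to rt; then cold 0.5 M HCl to pH 4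
Reagents that add atoms: lithium hydroxide, [Li+].[OH-] (its oxygen becomes the carboxyl OH)
Why: Saponification by acyl–oxygen cleavage at or below room temperature, conditions under which a primary TBS ether and the Z trisubstituted alkene should both persist.

Step 8
Reactants: 9 (1S,2S)-2-[(2E)-3-(3,4-dimethoxyphenyl)prop-2-enyl]-1-(4-methoxyphenyl)propane-1,3-diol; 14 (2Z)-2-[(tert-butyldimethylsilyloxy)methyl]but-2-enoic acid
Product: 15 (2S,4E)-5-(3,4-dimethoxyphenyl)-2-[(S)-hydroxy(4-methoxyphenyl)methyl]pent-4-enyl (2Z)-2-[(tert-butyldimethylsilyloxy)methyl]but-2-enoate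
Conditions: 14 (1.1 equiv), DIC (1.2 equiv), DMAP (10 mol %), CH2Cl2, −10 to 0 °C
Reagents that add atoms: none
Why: Steglich esterification, in which the hindered α,α-disubstituted acyl donor should discriminate strongly between the primary hydroxyl and the secondary benzylic one, while the low temperature and the small amount of DMAP limit any Z to E drift of the activated acid.

Step 9
Reactants: 15 the silyl ether from step 8
Product: 16 (2S,4E)-5-(3,4-dimethoxyphenyl)-2-[(S)-hydroxy(4-methoxyphenyl)methyl]pent-4-enyl (2Z)-2-(hydroxymethyl)but-2-enoate (target)
Conditions: TBAF, AcOH (1:1), THF, 0 °C to rt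
Reagents that add atoms: none
Why: Fluoride desilylation of a primary TBS ether, buffered with acetic acid so that no free alkoxide is present to move the acyl group to the benzylic hydroxyl and no acid strong enough to ionise that position.

**Compound list**

1 | (E)-2-(4-methoxyphenyl)vinylboronic acid | COc1ccc(/C=C/B(O)O)cc1 | starting material
2 | allyl bromide | C=CCBr | starting material
3 | (E)-1-methoxy-4-(penta-1,4-dienyl)benzene | C=CC/C=C/c1ccc(OC)cc1 | intermediate
4 | paraformaldehyde (drawn as formaldehyde) | C=O | starting material
5 | (4S,5S)-4-(4-methoxyphenyl)-5-(prop-2-enyl)-1,3-dioxane | C1OC[C@H](CC=C)[C@H](O1)c2ccc(OC)cc2 | intermediate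
6 | 1-{[(1S,2S)-1-(4-methoxyphenyl)-2-(trimethylsilyloxymethyl)pent-4-enyloxy]methyl}-2-(pyridin-2-yl)pyridinium triflate (not isolated) | C[Si](C)(C)OC[C@H](CC=C)[C@H](OC[n+]1ccccc1-c1ccccn1)c1ccc(OC)cc1.[O-]S(=O)(=O)C(F)(F)F | intermediate
7 | (1S,2S)-1-(4-methoxyphenyl)-2-(prop-2-enyl)propane-1,3-diol | OC[C@H](CC=C)[C@H](O)c1ccc(OC)cc1 | intermediate
8 | 3,4-dimethoxystyrene | C=Cc1ccc(OC)c(OC)c1 | starting material
9 | (1S,2S)-2-[(2E)-3-(3,4-dimethoxyphenyl)prop-2-enyl]-1-(4-methoxyphenyl)propane-1,3-diol | OC[C@H](C/C=C/c1ccc(OC)c(OC)c1)[C@H](O)c1ccc(OC)cc1 | intermediate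
10 | ethyl but-2-ynoate | CC#CC(=O)OCC | starting material
11 | ethyl (2E)-2-(diisobutylalumanyl)but-2-enoate (CH3 cis to CO2Et; not isolated) | C/C=C(/[Al](CC(C)C)CC(C)C)C(=O)OCC | intermediate
12 | ethyl (2Z)-2-(hydroxymethyl)but-2-enoate | C/C=C(/CO)C(=O)OCC | intermediate
13 | ethyl (2Z)-2-[(tert-butyldimethylsilyloxy)methyl]but-2-enoate | C/C=C(/CO[Si](C)(C)C(C)(C)C)C(=O)OCC | intermediate
14 | (2Z)-2-[(tert-butyldimethylsilyloxy)methyl]but-2-enoic acid | C/C=C(/CO[Si](C)(C)C(C)(C)C)C(=O)O | intermediate
15 | (2S,4E)-5-(3,4-dimethoxyphenyl)-2-[(S)-hydroxy(4-methoxyphenyl)methyl]pent-4-enyl (2Z)-2-[(tert-butyldimethylsilyloxy)methyl]but-2-enoate | C/C=C(/CO[Si](C)(C)C(C)(C)C)C(=O)OC[C@H](C/C=C/c1ccc(OC)c(OC)c1)[C@H](O)c1ccc(OC)cc1 | intermediate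
16 | (2S,4E)-5-(3,4-dimethoxyphenyl)-2-[(S)-hydroxy(4-methoxyphenyl)methyl]pent-4-enyl (2Z)-2-(hydroxymethyl)but-2-enoate | C/C=C(/CO)C(=O)OC[C@H](C/C=C/c1ccc(OC)c(OC)c1)[C@H](O)c1ccc(OC)cc1 | target

**Step count and risks**

Total steps: 9. Longest linear sequence: 6 (steps 1, 2, 3, 4, 8, 9); the acid branch (steps 5, 6, 7) joins at step 8.

Steps most likely to fail:

1. Step 2. What may go wrong: weak facial discrimination of an internal alkene inside the catalyst pocket, cationic oligomerisation of the electron-rich alkene, or loss of the trans relationship if a long-lived benzylic cation closes unselectively. The fallback uses known chemistry, sets out from allyl bromide 2 and comes back at diol 7, bypassing steps 1 to 3. Purchased ethyl 3-(4-methoxyphenyl)-3-oxopropanoate F1 would be hydrogenated over RuCl2[(R)-BINAP] in ethanol (Noyori reduction; this antipode is expected to give the S carbinol) to ethyl (3S)-3-hydroxy-3-(4-methoxyphenyl)propanoate F2. Its dianion (LDA, 2.2 equiv, THF, −50 to −20 °C) would be allylated with 2 in the Fráter–Seebach manner, anti to the alkoxide-bearing centre, to ethyl (2R,3S)-3-hydroxy-3-(4-methoxyphenyl)-2-(prop-2-enyl)propanoate F3. LiAlH4 in THF at 0 °C would then reduce the ester to 7.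

2. Step 3. What may go wrong: ionisation of the para-methoxybenzylic C–O bond once the ring has been opened under silyl activation, leading to epimerisation or substitution at C1, or incomplete hydrolysis at the pyridinium stage. The fallback sets out from dioxane 5 and comes back at diol 7, and it changes the activation from silylation to acylation. Acetolysis (Ac2O/AcOH, trace H2SO4, 0 °C) would acylate the primary ring oxygen and open the O–CH2–O unit to [(2S)-2-[(S)-(acetyloxymethoxy)(4-methoxyphenyl)methyl]pent-4-enyl] acetate F4. K2CO3 in MeOH would then remove both acetyl groups under basic, non-ionising conditions, the freed hemiformal losing formaldehyde to leave 7.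

3. Step 8. What may go wrong: Z to E isomerisation of the activated acyl unit through reversible conjugate addition of DMAP, and competing acylation of the benzylic hydroxyl. The fallback sets out from diol 9 (with acid 14) and comes back at 15. It is a Mitsunobu esterification (PPh3, DIAD, THF, 0 °C), in which the primary hydroxyl of 9 is activated as an oxyphosphonium ion and displaced by the carboxylate of 14. The acid never becomes an acyl electrophile, so its geometry cannot drift, and the hindered secondary carbinol should react far more slowly than the primary one.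

Further compounds
F1 | step 2 | ethyl 3-(4-methoxyphenyl)-3-oxopropanoate (purchased) | CCOC(=O)CC(=O)c1ccc(OC)cc1
F2 | step 2 | ethyl (3S)-3-hydroxy-3-(4-methoxyphenyl)propanoate | CCOC(=O)C[C@H](O)c1ccc(OC)cc1
F3 | step 2 | ethyl (2R,3S)-3-hydroxy-3-(4-methoxyphenyl)-2-(prop-2-enyl)propanoate | CCOC(=O)[C@H](CC=C)[C@H](O)c1ccc(OC)cc1
F4 | step 3 | [(2S)-2-[(S)-(acetyloxymethoxy)(4-methoxyphenyl)methyl]pent-4-enyl] acetate | CC(=O)OC[C@H](CC=C)[C@H](OCOC(C)=O)c1ccc(OC)cc1
F0 | step 8 | none | none
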